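All runs are calculated with constants of no real substance, and the scatter is random.

A rate constant in per second and one in per molar per second disagree about dilution, and two chemists disagree in just that way over these flasks.

common to all: gas 45 mM (held)
- summer: electrophile 0.40 M; protonated nucleophile 1.1 equiv; run made earlier
- Thursday's: electrophile 0.20 M; protonated nucleophile 1.10 equiv; time 5.0 min
- Saturday's: electrophile 0.20 M; protonated nucleophile 1.10 equiv; time 12 min

summer run (percent of the electrophile charged)

| time / s | electrophile / % | side product / % | target / % |
|---|---|---|---|
| 10.0 | 96 | 2 | 7 |
| 25.0 | 87 | 4 | 10 |
| 40.0 | 78 | 1 | 21 |
| 60.0 | 71 | 0 | 27 |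
| 90.0 | 61 | 3 | 39 |

(each reading ± 1.5 percentage points)

- the earlier runs were read with a standard deviation of 1.5 percentage points
- at the start none of the gas is in solution

- which of these there is most of at the end, counted by the electrophile in it, Thursday's (electrophile / target / side product)
- which of these there is most of at the end, counted by the electrophile in it, Saturday's (electrophile / target / side product)
- final amount of the leader among these, as a percentage of the electrophile charged, in Thursday's
- final amount of the leader among these, as a percentage of the electrophile charged, in Saturday's

Thursday's and Saturday's flasks hold 0.20 M of electrophile against 0.40 M in the summer run, at the same equivalents of protonated nucleophile, and they run longer.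

The first chemist holds that the electrophile loses a fixed share per unit time, whatever its concentration. From the last summer reading, 61 % at 90.0 s, she reads a half-life of the electrophile of 2.10 min, the time in which its percentage falls by a factor of 2, and she carries it unchanged to flasks of the same equivalents. That leaves 19.3 % of the electrophile in Thursday's flask and 1.92 % in Saturday's. In the summer run target took nearly all of the loss, so she expects target at 80.7 % and 98.1 %.

The second chemist says the electrophile must meet the protonated nucleophile, whose amount falls with it, so, counting the two charges as equal, the inverse of the fraction left grows in a straight line with time times concentration. The same reading then leaves 48.4 % in Thursday's flask and 28.1 % in Saturday's, with target at 51.6 % and 71.9 %. He adds that the reading at 40.0 s lies 2.3 percentage points under her curve, but the scatter is 1.5 points, and the summer run held one concentration.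

The forecast leans to his side: “Because the nucleophile probably participates, I lean towards the slower case but hedge.” It names target as leader in both flasks, at 58 % in Thursday's and 80 % in Saturday's, figures that lie between the two reckonings.

Target leads in both flasks: 76.7 % with 20.7 % of electrophile left in Thursday's, and 88.2 % with 5.30 % left in Saturday's. The forecast stands 19 points and 8.2 points low, and Thursday's electrophile lies near her 19.3 %.

    gas ⇌ free base, rate k1*(csat - [free base]) (kL = 0.308 s⁻¹)
    electrophile + nucleophile → acid set free + target (k = 2.69 M⁻¹ s⁻¹)
    acid set free + target → side product (k = 0.0590 M⁻¹ s⁻¹)
    acid set free + free base ⇌ salt of the base (K = 4840 M⁻¹, k = 11.1 M⁻¹ s⁻¹)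
    nucleophile + acid set free ⇌ protonated nucleophile, settled at all times (K = 16000 M⁻¹)
    nucleophile ⇌ dormant form (K = 2.90, k = 0.110 s⁻¹)

In Thursday's flask electrophile + nucleophile ran while [nucleophile] stood at 0.00199 M at 2.50 min and 0.00159 M at 5.00 min, far below the charged electrophile, a level near enough to steady to call the electrophile's fall close to pseudo-first-order. In Saturday's flask [nucleophile] had sunk to 9.53 × 10⁻⁴ M by 12.0 min, with electrophile at 5.30 % against her 1.92 %. For Saturday's recipe stopped at 3.0 min, her half-life gives 37.1 % of electrophile left, and that flask holds 36 %. His view belongs where protonated nucleophile is the limiting reagent: charged at 0.280 equiv in Saturday's recipe, it stands at 0 % of its charge after 12.0 min, with electrophile at 72 % and target at 27.3 %; with the other charges and the time held, target and electrophile end level at a charge of 0.511 equiv.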